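Atoms carry germacrane numbers. Ring A is the ten-membered carbocycle, ring B the furanone (O, C3, C2, C1, C10) and ring C the lactone. Ring B holds an α-oxygenated acyl unit, O–C10(CH3)–C1(=O), next to the C9 and C8 carbinols. This array is C1–C4 of commercial 2-C-methyl-D-ribono-1,4-lactone. The key step is a lactone-to-furanone ring switch. The acetylide of a Z-enyne (C2–C6, C15) opens the silylene-protected lactone at C1 (C1–C2 bond). The tertiary C10–OH then closes onto C3 (O–C3 bond) in the same flask, which also frees O8. Mitsunobu esterification inverts C8, sugar C5 becomes C7, and an allylchromium addition (C6–C7) closes rings A and C.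

Key step: step 3

Remark: the 2-methylbutanoate centre of the target is R, and (R)-2-methylbutanoic acid is taken as purchasable in enantiopure form. Sugar atoms map as C1→C1, C2→C10, 2-CH3→C14, C3→C9, C4→C8, C5→C7.

Step 1
Reactants: 1 (Z)-3-methylpent-2-en-4-yn-1-ol
Product: 2 tert-butyl(dimethyl){[(2Z)-3-methylpent-2-en-4-yn-1-yl]oxy}silane
Conditions: TBSCl, imidazole, CH2Cl2, 0 °C → rt
Reagents that add atoms: tert-butyldimethylsilyl chloride, CC(C)(C)[Si](C)(C)Cl
Why: Silyl ether formation masks O6, which would otherwise add 5-exo-dig to the ynone made in step 3; no stereocentre is involved and the Z alkene is untouched.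

Step 2
Reactants: 3 2-C-methyl-D-ribono-1,4-lactone
Product: 4 3,5-O-(di-tert-butylsilanediyl)-2-C-methyl-D-ribono-1,4-lactone
Conditions: tBu2Si(OTf)2, 2,6-lutidine, CH2Cl2/DMF, −20 → 0 °C
Reagents that add atoms: di-tert-butylsilyl bis(trifluoromethanesulfonate), CC(C)(C)[Si](OS(=O)(=O)C(F)(F)F)(OS(=O)(=O)C(F)(F)F)C(C)(C)C
Why: Cyclic silylene formation, in which the bis-triflate silylates the primary O5 first and closes a six-membered ring onto the secondary O3, as in the 3',5'-protection of ribonucleosides, while the tertiary C2–OH is too hindered to react; no stereocentre changes.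

Step 3
Reactants: 2 tert-butyl(dimethyl){[(2Z)-3-methylpent-2-en-4-yn-1-yl]oxy}silane; 4 3,5-O-(di-tert-butylsilanediyl)-2-C-methyl-D-ribono-1,4-lactone
Product: 8 (2R)-2-[(4R,5R)-2,2-di-tert-butyl-5-hydroxy-1,3,2-dioxasilinan-4-yl]-5-[(2Z)-4-(tert-butyldimethylsilyloxy)but-2-en-2-yl]-2-methylfuran-3(2H)-one, via lithium acetylide 5 (not isolated), via hydroxy ynone 6 (not isolated), via enaminone 7 (not isolated)
Conditions: 2 (2.2 equiv), n-BuLi (2.1 equiv), THF, −78 °C; 4, −78 → −40 °C; AcOH (2.2 equiv), −78 °C; Et2NH (3 equiv), EtOH, 0 °C → rt; aq. citric acid (pH 4), rt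
Reagents that add atoms: none
Why: One equivalent of lithium acetylide 5 deprotonates the tertiary C10–OH of 4 and a second adds once to the lactone carbonyl C1 (acetylide addition to an aldonolactone), which makes C1–C2; after neutralisation the adduct, a lactol trans-fused to the silylene ring and therefore strained, opens to the α'-hydroxy ynone 6 and so releases O8. Et2NH adds to C3 of 6 to give enaminone 7, and at pH 4 the C10–OH attacks C3 of its vinylogous iminium form and Et2NH leaves again, which makes O–C3; this amine-relayed cyclisation of α'-hydroxy ynones is the closest known reaction type and a classical entry to 3(2H)-furanones. Only ring B is closed: 5-exo-trig addition to C3=N+ followed by elimination, in sum a 5-endo-dig hydroalkoxylation of C2≡C3. No stereocentre is formed: C10 and C9 are carried over from 3, C10 is quaternary and cannot epimerise, and C8 keeps its ribo configuration until step 4. The step needs mono-addition (the tetrahedral lithium alkoxide persists at −78 °C), closure by O10 alone (O9 and O7 are locked in the silylene, O6 is silylated, O8 could only form a seven-membered ring) and retention of the Z C4=C5 bond (brief contact with the amine at or below room temperature). The acid quench before the amine stage keeps alkoxides away from the silyl groups, so that no silyl migration should occur.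

Step 4
Reactants: 8 furanone alcohol from step 3; 9 (R)-2-methylbutanoic acid
Product: 10 (4R,5S)-2,2-di-tert-butyl-4-{(2R)-5-[(2Z)-4-(tert-butyldimethylsilyloxy)but-2-en-2-yl]-2-methyl-3-oxo-2,3-dihydrofuran-2-yl}-1,3,2-dioxasilinan-5-yl (2R)-2-methylbutanoate
Conditions: 9 (2 equiv), PPh3, DIAD, toluene, 0 °C → rt
Reagents that add atoms: none
Why: Mitsunobu esterification inverts C8 (R to S) by SN2 attack of the carboxylate on the equatorial, phosphonium-activated C8–OH of the dioxasilinane chair, whose axial approach path is flanked only by the two ring oxygens, and the centre of 9 is not at risk because the acid is never activated.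

Step 5
Reactants: 10 silylene-protected ester from step 4
Product: 11 (2S,3R)-1,3-dihydroxy-3-{(2R)-5-[(2Z)-4-hydroxybut-2-en-2-yl]-2-methyl-3-oxo-2,3-dihydrofuran-2-yl}propan-2-yl (2R)-2-methylbutanoate
Conditions: HF·pyridine, pyridine, THF, 0 °C → rt; pH 7 phosphate buffer
Reagents that add atoms: none
Why: Fluoride-mediated desilylation removes the silylene and the primary TBS ether together, and the pyridine buffer and neutral work-up should suppress 1,2-migration of the α-branched acyl group from O8 to O7 or O9.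

Step 6
Reactants: 11 triol from step 5
Product: 12 (2R,3R)-3-hydroxy-3-{(2R)-2-methyl-3-oxo-5-[(2Z)-4-oxobut-2-en-2-yl]-2,3-dihydrofuran-2-yl}-1-oxopropan-2-yl (2R)-2-methylbutanoate (same spatial arrangement as 11; the C8 label changes by priority only)
Conditions: TEMPO (cat.), PhI(OAc)2 (2.3 equiv), CH2Cl2, rt
Reagents that add atoms: none
Why: Oxoammonium (TEMPO/PhI(OAc)2) oxidation takes both primary alcohols (C6, C7) to aldehydes and leaves the C9–OH next to quaternary C10 alone, and its non-basic medium should preserve the Z-enal and the C8 centre α to the new aldehyde.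

Step 7
Reactants: 12 dialdehyde from step 6; 13 methyl propiolate
Product: 15 methyl (4S,5R)-3,5-dihydroxy-2-methylidene-4-{[(2R)-2-methylbutanoyl]oxy}-5-{(2R)-2-methyl-3-oxo-5-[(2Z)-4-oxobut-2-en-2-yl]-2,3-dihydrofuran-2-yl}pentanoate (both C7 epimers), via vinylalane 14 (not isolated)
Conditions: 13, iBu2AlH, NMO, THF, 0 °C; then 12 (14: 2.2 equiv), −78 → −20 °C; aq. potassium sodium tartrate
Reagents that add atoms: none
Why: Vinylalumination, the non-basic equivalent of a Morita–Baylis–Hillman reaction, joins C11 to C7; one equivalent of 14 is consumed by the C9–OH, the α-acyloxy aliphatic aldehyde C7 should react well before the conjugated Z-enal C6, and the new C7 carbinol centre need not be controlled because step 8 erases it.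

Step 8
Reactants: 15 allylic alcohol from step 7
Product: 16 methyl (2Z,4S,5R)-2-(bromomethyl)-5-hydroxy-4-{[(2R)-2-methylbutanoyl]oxy}-5-{(2R)-2-methyl-3-oxo-5-[(2Z)-4-oxobut-2-en-2-yl]-2,3-dihydrofuran-2-yl}pent-2-enoate
Conditions: NBS, Me2S (premixed), CH2Cl2, 0 °C → rt
Reagents that add atoms: N-bromosuccinimide, O=C1CCC(=O)N1Br
Why: Corey–Kim-type activation of the Baylis–Hillman-type alcohol followed by SN2' attack of bromide gives the favoured Z-2-(bromomethyl)enoate, whereas the neopentyl-like C9–OH can only form an alkoxysulfonium salt that reverts on work-up.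

Step 9
Reactants: 16 allylic bromide aldehyde from step 8
Product: 19 target CNP0146060.1, via allylchromium species 17 (not isolated), via hydroxy ester 18 (not isolated)
Conditions: CrCl2 (10 equiv), THF/DMF (2 mM, slow addition), rt; aq. NH4Cl; crude, PPTS (cat.), CH2Cl2, rt
Reagents that add atoms: none
Why: Intramolecular Nozaki–Hiyama allylation (Barbier-type macrocyclisation, an established way to close germacranolide rings at C6–C7) followed by lactonisation: CrCl2 turns the bromide into allylchromium 17, which tolerates the free C9–OH and adds through C7 to the C6 aldehyde in a chair-like transition state with C5 and C8 equatorial, so that the anti (6R,7S) pair needed for trans-fused ring C should result, the C7 face being selected by C8 (C8–H eclipsed with the alkene to avoid A(1,3) strain, new bond anti to the C9 branch), and O6 of 18 then displaces methoxide from C12.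

Compound list
1 | (Z)-3-methylpent-2-en-4-yn-1-ol | C#C/C(C)=C\CO | starting material
2 | tert-butyl(dimethyl){[(2Z)-3-methylpent-2-en-4-yn-1-yl]oxy}silane | C#C/C(C)=C\CO[Si](C)(C)C(C)(C)C | intermediate
3 | 2-C-methyl-D-ribono-1,4-lactone, (3R,4R,5R)-3,4-dihydroxy-5-(hydroxymethyl)-3-methyloxolan-2-one | O=C1[C@](C)(O)[C@H](O)[C@H](O1)CO | starting material
4 | 3,5-O-(di-tert-butylsilanediyl)-2-C-methyl-D-ribono-1,4-lactone (free tertiary OH) | O=C1[C@](C)(O)[C@H](O[Si](C(C)(C)C)(C(C)(C)C)OC2)[C@@H]2O1 | intermediate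
5 | lithium acetylide of 2 | [Li]C#C/C(C)=C\CO[Si](C)(C)C(C)(C)C | intermediate
6 | α'-hydroxy ynone (open form of the lactol): C6H2(OTBS)–C5H=C4(CH3)–C3≡C2–C1(=O)–C10(CH3)(OH)–dioxasilinane (C9, C8–OH, C7); 4Z; C8–C10 as in 4 | CC(C)(C)[Si](C)(C)OC/C=C(/C)C#CC(=O)[C@](C)(O)[C@H](O[Si](C(C)(C)C)(C(C)(C)C)OC1)[C@@H]1O | intermediate
7 | enaminone, 6 with Et2N on C3 and H on C2 (push–pull C2=C3 bond, geometry not fixed) | CC(C)(C)[Si](C)(C)OC/C=C(/C)C(N(CC)CC)=CC(=O)[C@](C)(O)[C@H](O[Si](C(C)(C)C)(C(C)(C)C)OC1)[C@@H]1O | intermediate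
8 | (2R)-2-[(4R,5R)-2,2-di-tert-butyl-5-hydroxy-1,3,2-dioxasilinan-4-yl]-5-[(2Z)-4-(tert-butyldimethylsilyloxy)but-2-en-2-yl]-2-methylfuran-3(2H)-one | CC(C)(C)[Si](C)(C)OC/C=C(/C)C1=CC(=O)[C@](C)(O1)[C@H](O[Si](C(C)(C)C)(C(C)(C)C)OC2)[C@@H]2O | intermediate
9 | (R)-2-methylbutanoic acid | CC[C@@H](C)C(=O)O | starting material
10 | (4R,5S)-dioxasilinan-5-yl (2R)-2-methylbutanoate of the furanone (C8 inverted) | CC(C)(C)[Si](C)(C)OC/C=C(/C)C1=CC(=O)[C@](C)(O1)[C@H](O[Si](C(C)(C)C)(C(C)(C)C)OC2)[C@H]2OC(=O)[C@H](C)CC | intermediate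
11 | seco triol (C6–OH, C7–OH, C9–OH; C8 ester; 4Z; 8S,9R,10R,2'R) | OC/C=C(/C)C1=CC(=O)[C@](C)(O1)[C@H](O)[C@@H](OC(=O)[C@H](C)CC)CO | intermediate
12 | seco dialdehyde (C6 and C7 aldehydes; 4Z; stereocentres spatially as in 11) | O=C/C=C(/C)C1=CC(=O)[C@](C)(O1)[C@H](O)[C@@H](OC(=O)[C@H](C)CC)C=O | intermediate
13 | methyl propiolate | C#CC(=O)OC | starting material
14 | [1-(methoxycarbonyl)vinyl]diisobutylaluminium | C=C(C(=O)OC)[Al](CC(C)C)CC(C)C | intermediate
15 | Baylis–Hillman-type carbinol (C7–OH, both epimers; C11=C13H2; C12 methyl ester) | O=C/C=C(/C)C1=CC(=O)[C@](C)(O1)[C@H](O)[C@@H](OC(=O)[C@H](C)CC)C(O)C(=C)C(=O)OC | intermediate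
16 | Z-allylic bromide (C13H2Br, C7=C11, C8 cis to CH2Br) with C6 Z-enal | O=C/C=C(/C)C1=CC(=O)[C@](C)(O1)[C@H](O)[C@@H](OC(=O)[C@H](C)CC)/C=C(\CBr)C(=O)OC | intermediate
17 | allylchromium dichloride derived from 16 | O=C/C=C(/C)C1=CC(=O)[C@](C)(O1)[C@H](O)[C@@H](OC(=O)[C@H](C)CC)/C=C(\C[Cr](Cl)Cl)C(=O)OC | intermediate
18 | ring-A hydroxy ester (6R-OH, 7S, C11=C13H2, C12 methyl ester) | COC(=O)C(=C)[C@H]1[C@H](O)/C=C(/C)C2=CC(=O)[C@](C)(O2)[C@H](O)[C@H]1OC(=O)[C@H](C)CC | intermediate
19 | CNP0146060.1, (4Z,6R,7S,8S,9R,10R)-9-hydroxy-1-oxo-3,10-epoxygermacra-2,4,11(13)-trien-12,6-olid-8-yl (2R)-2-methylbutanoate | C=C1C(=O)O[C@@H]2/C=C(/C)C3=CC(=O)[C@](C)(O3)[C@H](O)[C@@H](OC(=O)[C@H](C)CC)[C@@H]12 | target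

Total step count: 9. Longest linear sequence: 8 steps (3 → 19 through steps 2–9; equally 1 → 19 through steps 1 and 3–9).

Steps most likely to fail

Step 9. The allylchromium may add in the syn mode (C8 axial) or to the wrong C7 face. It may also lose the C8 acyloxy group by reductive 1,4-elimination, and oligomerisation may compete with ring closure. The fallback runs from 12 back to 19. It accepts the syn mode and corrects C6 during lactone formation.
- Vinylalumination of 12 with allyl propiolate in place of 13 should give the allyl ester carbinol F1.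
- NBS/Me2S should give the Z-allylic bromide allyl ester F2.
- Indium powder in THF/H2O at high dilution should give the 6-epi hydroxy allyl ester F3. Under these conditions 2-(bromomethyl)enoates of this geometry add syn and the hydroxy ester stays open.
- Pd(PPh3)4/PhSiH3 frees the 6-epi seco acid F4.
- PPh3/DIAD then closes ring C by SN2 attack of the carboxylate on the activated allylic C6–OH with inversion (Mitsunobu lactonisation), giving 19.

Step 3. The lactol may resist opening, the alkoxide may attack the silylene, or the amine may isomerise the Z C4=C5 bond through reversible conjugate addition. The fallback runs from 2 and 4 back to 8. It replaces the alkyne by a ketone enolate.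
- Ph3PAuCl/AgOTf-catalysed Markovnikov hydration of 2 (dioxane/H2O) should give (Z)-5-(tert-butyldimethylsilyloxy)-3-methylpent-3-en-2-one F5.
- Its kinetic enolate (LiN(iPr)2, THF, −78 °C, 3 equiv) is acylated at C2 by lactone 4 (crossed Claisen condensation) to give the α'-hydroxy 1,3-diketone F6.
- Acidifying the same flask (aq. HCl, THF) brings about the classical cyclodehydration: 5-exo-trig attack of C10–OH on the C3 ketone, then loss of water, to give 8. Both ring-B bonds still arise in one flask.

Step 4. Substitution may stall because quaternary C10 shields C8, or elimination and acyl scrambling may take over. The fallback runs from 3 back to 10. It moves the inversion to the start, where it is a known carbohydrate operation.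
- Selective tosylation of the primary OH of 3 (TsCl, pyridine, 0 °C) should give 5-O-tosyl-2-C-methyl-D-ribono-1,4-lactone F7.
- Aq. KOH opens the lactone and the C4 alkoxide closes the 4,5-epoxide. On acidification the carboxylate opens the epoxide at C4 (5-exo-tet) with inversion, giving 2-C-methyl-L-lyxono-1,4-lactone F8.
- The conditions of step 2 give its 3,5-O-silylene derivative F9.
- The conditions of step 3 with 2 give the C8-epimeric furanone alcohol F10, which already has the C8 configuration of the target.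
- Acylation with retention (9, EDC·HCl, DMAP, CH2Cl2, Steglich esterification) gives 10.

Further compounds
F1 | step 9 | allyl ester carbinol (15 with allyl in place of methyl) | O=C/C=C(/C)C1=CC(=O)[C@](C)(O1)[C@H](O)[C@@H](OC(=O)[C@H](C)CC)C(O)C(=C)C(=O)OCC=C
F2 | step 9 | Z-allylic bromide allyl ester | O=C/C=C(/C)C1=CC(=O)[C@](C)(O1)[C@H](O)[C@@H](OC(=O)[C@H](C)CC)/C=C(\CBr)C(=O)OCC=C
F3 | step 9 | 6-epi hydroxy allyl ester (ring A closed, 6S-OH) | C=CCOC(=O)C(=C)[C@H]1[C@@H](O)/C=C(/C)C2=CC(=O)[C@](C)(O2)[C@H](O)[C@H]1OC(=O)[C@H](C)CC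
F4 | step 9 | 6-epi seco acid | OC(=O)C(=C)[C@H]1[C@@H](O)/C=C(/C)C2=CC(=O)[C@](C)(O2)[C@H](O)[C@H]1OC(=O)[C@H](C)CC
F5 | step 3 | (Z)-5-(tert-butyldimethylsilyloxy)-3-methylpent-3-en-2-one | CC(=O)/C(C)=C\CO[Si](C)(C)C(C)(C)C
F6 | step 3 | α'-hydroxy 1,3-diketone | CC(C)(C)[Si](C)(C)OC/C=C(/C)C(=O)CC(=O)[C@](C)(O)[C@H](O[Si](C(C)(C)C)(C(C)(C)C)OC1)[C@@H]1O
F7 | step 4 | 5-O-tosyl-2-C-methyl-D-ribono-1,4-lactone | O=C1[C@](C)(O)[C@H](O)[C@H](O1)COS(=O)(=O)c2ccc(C)cc2
F8 | step 4 | 2-C-methyl-L-lyxono-1,4-lactone | O=C1[C@](C)(O)[C@H](O)[C@@H](O1)CO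
F9 | step 4 | 3,5-O-(di-tert-butylsilanediyl)-2-C-methyl-L-lyxono-1,4-lactone | O=C1[C@](C)(O)[C@H](O[Si](C(C)(C)C)(C(C)(C)C)OC2)[C@H]2O1
F10 | step 4 | C8-epimeric furanone alcohol (8 with 5S-OH) | CC(C)(C)[Si](C)(C)OC/C=C(/C)C1=CC(=O)[C@](C)(O1)[C@H](O[Si](C(C)(C)C)(C(C)(C)C)OC2)[C@H]2O
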